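The pitfall with a substrate that falls fast is to read each point it loses as a point of target on the way, when the north-west run shows the two moving at different speeds.

- north-west: substrate 20 mM; gas phase 7.2 mM (held); the very flask that is asked about, followed so far
- flask: substrate 20 mM; gas phase 7.2 mM (held); time 1.0 h

north-west run (percent of the substrate charged)

| time / min | target / % | substrate / % |
|---|---|---|
| 0.667 | 0.7 | 93.9 |
| 1.33 | 0.5 | 88.8 |
| 2.00 | 1.2 | 83.0 |
| 3.00 | 3.1 | 73.9 |
| 4.00 | 5.2 | 66.7 |
| 5.00 | 6.4 | 59.8 |

(each reading ± 0.5 percentage points)

- what was read earlier has a scatter of 0.5 percentage points, one standard deviation
- at the start none of the gas phase is in solution

- amount of target at 1.0 h, in percent of the substrate charged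
- concentration of dissolved gas in solution at 6.0 min, in percent of saturation
- the change that raises the amount of target at 1.0 h, in percent of the substrate charged most ("none" if none brings more than 2 percentage points) (green / red / none)
- amount of target at 1.0 h, in percent of the substrate charged, after red

- green: doubling the saturation concentration of gas phase, all else as stated
- red: doubling the transfer coefficient of the gas phase, all else as stated

Reckon with rates. In the north-west run, which is the flask asked about followed so far, the substrate loses a steady fraction of itself, 0.104 /min, a pseudo-first-order fall with a half-life of 6.66 min, and it shows no wait for the gas. The target starts more slowly, with 7.06% of the substrate's loss up to 2.00 min, in a flask that began with none of the gas phase in solution. Between 3.00 min and 5.00 min the target gains 3.3 percentage points while the substrate loses 14 points, which gives 23.4%; call this the capture share, the target won per point of substrate lost, an instantaneous selectivity.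

Now freeze it, betting that the dissolved gas has stopped climbing. The target's rate then follows the substrate's, and from the last reading to 1.0 h it shrinks to 0.00328 of its value, because the half-life is shorter than the hour. The accumulated rate is therefore the capture share of the substrate standing at the last reading, and your reckoning ends at 20.4%, give or take 3 points from the scatter of the target readings.

The forecast, which differs from this reckoning, gives 95%, 93% of saturation at 6.0 min, green as the best change and 96% after red, and holds that “transfer barely limits”.

The flask gives 17.1%, 43.0% of saturation at 6.0 min, green as the best change with 8 points against 4.2 points for red, and 21.2% after red.

    2 dissolved gas → self-condensation product (k = 13.0 /M/min)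
    target ⇌ isomer of the product (K = 0.130, k = 0.00560 /min)
    substrate + target → side product B (k = 3.20 /M/min)
    gas phase ⇌ dissolved gas, rate k4*(csat - [dissolved gas]) (kL = 0.180 /min)
    substrate → side product A (k = 0.0850 /min)
    substrate + dissolved gas → target (k = 9.80 /M/min)

Carried from the state of this flask at 0.100 h, with 7.48% of target and 52.5% of substrate, the capture share read from the run, 23.4%, gives 19.8%, and the flask's own share over that stretch is 18.2%, while at 1.0 h, with 0.033% of the substrate left, its half-life by turning into side product A, 0.14 h, is shorter than the 0.27 h by its turning with dissolved gas into target. The neighbouring flask charged with 80 mM of substrate keeps 0.027% of its charge at 1.0 h, so its whole-run capture share is its target, 7.81%, about half of the 17.1% in this flask.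

The numbers in the tables come from a simulation on assumed constants; scatter was added.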